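All runs come from a simulation on assumed constants; scatter was added.

If a flask stalls, first ask how long it takes to reach the stall, because that time tells you whether a late reading already gives the end. Here J and D join to links X in a closed, stirred flask. Winter is this very flask, followed so far, and dusk carries more J.

common to all: temperature 20 °C

| flask | J | D | L | remark | time |
|---|---|---|---|---|---|
| winter | 0.050 M | 0.055 M | 0.025 M | the very flask that is asked about, followed so far |  |
| dusk | 0.075 M | 0.055 M | 0.025 M | run made earlier |  |
| flask | 0.050 M | 0.0550 M | 0.0250 M |  | 15 h |

| run | time / h | X / % | J / % |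
|---|---|---|---|
| winter | 0.667 | 36 | 66 |
| winter | 2.00 | 49 | 53 |
| winter | 3.00 | 55 | 46 |
| winter | 5.00 | 62 | 38 |
| winter | 6.00 | 62 | 37 |
| winter | 10.0 | 63 | 32 |
| dusk | 2.50 | 41 | 59 |
| dusk | 5.00 | 47 | 54 |
| dusk | 8.00 | 47 | 55 |
| dusk | 10.0 | 48 | 55 |
| dusk | 12.0 | 49 | 53 |
| dusk | 15.0 | 48 | 51 |

(each reading ± 1.5 percentage points)

- north-east: at 15 h take out 90 % of the X then present, then wait 30 h
- west: at 15 h add D, 100 % of the amount charged, then wait 30 h
- south-east: at 15 h raise the temperature by 25 K, then wait 30 h
- north: change nothing and wait 30 h more

- removed X is counted in
- the earlier runs were read with a standard deviation of 1.5 percentage points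
- additions bring no volume worth counting
- the earlier runs do not show what temperature does; that part of a forecast is a guess

1. X, in percent of the J first charged, at 15 h
2. the remedy with the largest gain of X, or "none" below 2 percentage points (north-east / west / south-east / north / none)
3. X present, with what was taken out counted in, in percent of the J first charged, after north-east
4. X present, with what was taken out counted in, in percent of the J first charged, after north

Start with the plateau. Replace the flat end of the winter curve by its mean: X from 5.00 h on averages 62.3 %. Now measure the gap, the distance of X below that plateau. The winter reading at 3.00 h leaves 7.3 percentage points, so the time in which the gap halves, averaged over that stretch, is 0.972 h. Carry this gap half-life.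

Count with it. The 15 h hold 15.4 of them, and the further 30 h hold 30.9. Because the gap half-life is much shorter than the time asked about, winter should stand on its plateau by then. This count shows that the curve has levelled, not why it has. So commit to the plateau, for north as well.

Try it on dusk. Its X from 10.0 h on averages 48.3 %, and its reading at 2.50 h gives 0.919 h, close to the winter value.

The weak link is the plateau, which rests on one column. The J lost over the same winter readings gives 64.3 %, higher than the X mean, and each mean carries a scatter of 0.00866. Take the middle, 63.3 %. The gap half-life then becomes 1.03 h, and the count stands.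

The forecast gives 63 % now, 63.5 % after north and 77 % after north-east, and it names west as best. Of the stall it says: “I favour reversibility, though not firmly”.

The flask gives 66.8 % now, 67.3 % after north and 74.4 % after north-east, with west best at a gain of 23 points.

    J + D ⇌ X + Q (K = 0.710, k = 0.00640 M⁻¹ s⁻¹, Ea = 71.0 kJ mol⁻¹, ΔH = 11.0 kJ mol⁻¹)
    D + Q ⇌ E, settled at all times (K = 1800 M⁻¹, ΔH = 1.00 kJ mol⁻¹)
    L + Q → Z (k = 0.250 M⁻¹ s⁻¹, Ea = 44.0 kJ mol⁻¹)
    D ⇌ G (K = 3.00, k = 2.00 × 10⁻⁴ s⁻¹, Ea = 85.0 kJ mol⁻¹, ΔH = −72.0 kJ mol⁻¹)
    (constants at 20 °C)

In this flask at 15.0 h, the step J + D ⇌ X + Q relaxes, both ways together, with a half-life of 0.438 h, short against the 15 h and shorter than the gap half-life of 0.972 h. Its backward rate then stands at 95.3 % of its forward rate, with 33 % of the J charged and 6.3 % of the D charged left unbound, and at 150 h X reads 67.3 %.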